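The route rests on opening the dihydropyranone ring (O1, C2, C3, C4, C4a, C8a) of the chromanone to an aryl tiglate: the C4 ketone sits on C4a, ortho to the phenol oxygen O1 on C8a, and C2–C3 is the alkene of a tigloyl group. In one flask a photo-Fries 1,3-acyl shift carries the tigloyl group from O1 to the only free ring carbon (C4–C4a) and (−)-quinine then adds O1 to C2, setting the cis-2,3-dimethyl pair. The precursor is the O1 tiglate of a bis-MOM, C6-prenylated phloroglucinol that already bears the (S)-configured methyl hexanoate side chain, installed by an iminium-catalysed Friedel–Crafts reaction.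

Key step: step 7

Assumption: (−)-quinine is taken to induce the (2R,3S) sense in 18, as it does in closely related o-tigloylphenols; if the sense were reversed, (+)-quinidine would be used instead.

Step 1
Reactants: 1 resorcinol; 2 chloromethyl methyl ether
Product: 3 1,3-bis(methoxymethoxy)benzene
Conditions: NaH (2.4 equiv), MOMCl (2.3 equiv), DMF, 0 °C → rt
Reagents that add atoms: chloromethyl methyl ether (2), COCCl
Why: Williamson-type O-alkylation of both phenoxides gives the two MOM ethers, which later direct the lithiation and should survive base, light and amine catalysts.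

Step 2
Reactants: 3 1,3-bis(methoxymethoxy)benzene; 4 1-bromo-3-methylbut-2-ene (prenyl bromide)
Product: 6 1,3-bis(methoxymethoxy)-2-(3-methylbut-2-en-1-yl)benzene, via aryllithium 5 (not isolated)
Conditions: n-BuLi (1.1 equiv), THF, 0 °C → rt; then CuBr·SMe2 (10 mol %), prenyl bromide, −78 °C → rt
Reagents that add atoms: 1-bromo-3-methylbut-2-ene (4), CC(C)=CCBr
Why: Directed ortho-metalation occurs only at C2 between the two coordinating OMOM groups, and the aryl metal should be alkylated at the primary carbon of the allylic bromide (SN2) to give the prenyl arene.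

Step 3
Reactants: 6 1,3-bis(methoxymethoxy)-2-(3-methylbut-2-en-1-yl)benzene; 7 bis(pinacolato)diboron; 8 hydrogen peroxide
Product: 10 3,5-bis(methoxymethoxy)-4-(3-methylbut-2-en-1-yl)phenol, via aryl pinacol boronate 9 (not isolated)
Conditions: [Ir(OMe)(cod)]2 (1.5 mol %), 4,4'-di-tert-butyl-2,2'-bipyridine (3 mol %), B2pin2 (1.0 equiv), THF, 70 °C; then 30% aq. H2O2, 2 M aq. NaOH, 0 °C
Reagents that add atoms: hydrogen peroxide (8), OO (oxygen of the phenol); bis(pinacolato)diboron (7), CC1(C)OB(OC1(C)C)B1OC(C)(C)C(C)(C)O1 (boryl group of 9 only)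
Why: Iridium-catalysed C–H borylation is sterically controlled and should take the only C–H without an ortho substituent (C5, meta to both OMOM groups), and oxidation of the boronate (1,2-aryl shift from boron to oxygen) then gives the symmetrical phenol.

Step 4
Reactants: 10 3,5-bis(methoxymethoxy)-4-(3-methylbut-2-en-1-yl)phenol; 11 (E)-hex-2-enal
Product: 12 (4S)-5,7-bis(methoxymethoxy)-6-(3-methylbut-2-en-1-yl)-4-propyl-3,4-dihydro-2H-chromen-2-ol (mixture of C2 epimers)
Conditions: (R)-2-[diphenyl(trimethylsilyloxy)methyl]pyrrolidine (20 mol %), PhCO2H (20 mol %), toluene, 0 °C → rt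
Reagents that add atoms: (E)-hex-2-enal (11), CCC/C=C/C=O
Why: Iminium-catalysed asymmetric Friedel–Crafts alkylation/hemiacetalisation: either of the two equivalent ortho carbons of the phenol attacks C3 of the (E)-iminium ion on its Si face, because the diphenyl(silyloxy)methyl group of the (R)-catalyst shields the Re face, which sets the (S) centre, and the phenol oxygen traps the aldehyde as the lactol and is thereby marked as the future O1.

Step 5
Reactants: 12 (4S)-5,7-bis(methoxymethoxy)-6-(3-methylbut-2-en-1-yl)-4-propyl-3,4-dihydro-2H-chromen-2-ol; 13 methanol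
Product: 15 methyl (3S)-3-[6-hydroxy-2,4-bis(methoxymethoxy)-3-(3-methylbut-2-en-1-yl)phenyl]hexanoate, via lactone 14 (not isolated)
Conditions: n-Pr4N[RuO4] (5 mol %), N-methylmorpholine N-oxide (1.5 equiv), 4 Å molecular sieves, CH2Cl2, rt; then MeOH, NaOMe (1.2 equiv), 0 °C; AcOH
Reagents that add atoms: methanol (13), CO
Why: Ley–Griffith oxidation of the lactol gives the lactone 14, whose aryl ester is opened by methoxide (transesterification) to the methyl ester, which frees as the only phenol the oxygen that becomes O1 and touches no bond of the stereocentre.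

Step 6
Reactants: 15 methyl (3S)-3-[6-hydroxy-2,4-bis(methoxymethoxy)-3-(3-methylbut-2-en-1-yl)phenyl]hexanoate; 16 tiglic acid ((2E)-2-methylbut-2-enoic acid)
Product: 17 methyl (3S)-3-[2,4-bis(methoxymethoxy)-3-(3-methylbut-2-en-1-yl)-6-{[(2E)-2-methylbut-2-enoyl]oxy}phenyl]hexanoate
Conditions: tiglic acid (1.5 equiv), DCC (1.5 equiv), DMAP (10 mol %), CH2Cl2, 0 °C → rt
Reagents that add atoms: tiglic acid (16), C/C=C(\C)C(=O)O
Why: Steglich esterification acylates the single free phenol under near-neutral conditions, which should avoid relactonisation onto the side-chain ester and deconjugation of the (E)-tigloyl group.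

Step 7
Reactants: 17 methyl (3S)-3-[2,4-bis(methoxymethoxy)-3-(3-methylbut-2-en-1-yl)-6-{[(2E)-2-methylbut-2-enoyl]oxy}phenyl]hexanoate
Product: 19 methyl (3S)-3-[(2R,3S)-5,7-bis(methoxymethoxy)-2,3-dimethyl-6-(3-methylbut-2-en-1-yl)-4-oxo-3,4-dihydro-2H-chromen-8-yl]hexanoate, via o-hydroxyaryl tigloyl ketone 18 (not isolated)
Conditions: hν (254 nm, low-pressure Hg lamp, quartz), degassed cyclohexane, rt; then solvent exchange to chlorobenzene, (−)-quinine (20 mol %), rt, dark
Reagents that add atoms: none
Why: Irradiation at 254 nm cleaves the ester O1–C(acyl) bond to a solvent-caged aryloxyl/tigloyl radical pair that recombines at C4a and tautomerises to the o-hydroxyaryl tigloyl ketone 18 (photo-Fries 1,3-acyl shift, C4–C4a bond), whose hydrogen-bonded chromophore then dissipates light by excited-state proton transfer and so protects the (E)-enone. (−)-Quinine next activates the O1–H phenol with its quinuclidine nitrogen and O1 adds to C2 in a 6-endo-trig oxa-Michael closure of the dihydropyranone ring (O1–C2 bond). The closest known reactions are the one-pot photo-Fries/oxa-Michael synthesis of chroman-4-ones from aryl enoates and the cinchona-alkaloid-catalysed intramolecular oxa-Michael addition of o-tigloylphenols to cis-2,3-dimethylchroman-4-ones. C2 (R) is set by the catalyst-controlled face of O1 attack on the (E)-enone, and C3 (S) by kinetic protonation of the ring enol anti to the new C2 methyl group by the quinuclidinium ion, which gives the cis isomer. Regioselectivity is secured by the substrate: the other ortho carbon and the para carbon of the ester bear alkyl groups, so the acyl group can only settle on C4a, and O1 is the only free phenol because the oxygens on C5 and C7 are MOM ethers. The step needs kinetic cis over thermodynamic trans selectivity, which the weak amine base, the apolar solvent and room temperature should secure by not enolising the product.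

Step 8
Reactants: 19 methyl (3S)-3-[(2R,3S)-5,7-bis(methoxymethoxy)-2,3-dimethyl-6-(3-methylbut-2-en-1-yl)-4-oxo-3,4-dihydro-2H-chromen-8-yl]hexanoate
Product: 20 methyl (3S)-3-[(2R,3S)-5,7-dihydroxy-2,3-dimethyl-6-(3-methylbut-2-en-1-yl)-4-oxo-3,4-dihydro-2H-chromen-8-yl]hexanoate (CNP0068017.4)
Conditions: 3 M aq. HCl, MeOH, 30 °C; NaHCO3 before concentration
Reagents that add atoms: none
Why: Acid-catalysed transacetalisation of both MOM ethers to methanol frees the two phenols without any base, so the epimerisable cis C3 centre and the ring regiochemistry should stay intact, while methanol as solvent keeps the side-chain ester open and the mild acid should leave the prenyl group alone.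

Compound list
1 | resorcinol | Oc1cccc(O)c1 | starting material
2 | chloromethyl methyl ether | COCCl | starting material
3 | 1,3-bis(methoxymethoxy)benzene | COCOc1cccc(OCOC)c1 | intermediate
4 | 1-bromo-3-methylbut-2-ene | CC(C)=CCBr | starting material
5 | [2,6-bis(methoxymethoxy)phenyl]lithium | [Li]c1c(OCOC)cccc1OCOC | intermediate (not isolated)
6 | 1,3-bis(methoxymethoxy)-2-(3-methylbut-2-en-1-yl)benzene | COCOc1cccc(OCOC)c1CC=C(C)C | intermediate
7 | bis(pinacolato)diboron | CC1(C)OB(OC1(C)C)B1OC(C)(C)C(C)(C)O1 | starting material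
8 | hydrogen peroxide | OO | starting material
9 | 2-[3,5-bis(methoxymethoxy)-4-(3-methylbut-2-en-1-yl)phenyl]-4,4,5,5-tetramethyl-1,3,2-dioxaborolane | COCOc1cc(cc(OCOC)c1CC=C(C)C)B1OC(C)(C)C(C)(C)O1 | intermediate (not isolated)
10 | 3,5-bis(methoxymethoxy)-4-(3-methylbut-2-en-1-yl)phenol | COCOc1cc(O)cc(OCOC)c1CC=C(C)C | intermediate
11 | (E)-hex-2-enal | CCC/C=C/C=O | starting material
12 | (4S)-5,7-bis(methoxymethoxy)-6-(3-methylbut-2-en-1-yl)-4-propyl-3,4-dihydro-2H-chromen-2-ol (C2 epimers) | CCC[C@H]1CC(O)Oc2cc(OCOC)c(CC=C(C)C)c(OCOC)c21 | intermediate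
13 | methanol | CO | starting material
14 | (4S)-5,7-bis(methoxymethoxy)-6-(3-methylbut-2-en-1-yl)-4-propyl-3,4-dihydro-2H-chromen-2-one | CCC[C@H]1CC(=O)Oc2cc(OCOC)c(CC=C(C)C)c(OCOC)c21 | intermediate (not isolated)
15 | methyl (3S)-3-[6-hydroxy-2,4-bis(methoxymethoxy)-3-(3-methylbut-2-en-1-yl)phenyl]hexanoate | CCC[C@@H](CC(=O)OC)c1c(O)cc(OCOC)c(CC=C(C)C)c1OCOC | intermediate
16 | tiglic acid, (2E)-2-methylbut-2-enoic acid | C/C=C(\C)C(=O)O | starting material
17 | methyl (3S)-3-[2,4-bis(methoxymethoxy)-3-(3-methylbut-2-en-1-yl)-6-{[(2E)-2-methylbut-2-enoyl]oxy}phenyl]hexanoate | CCC[C@@H](CC(=O)OC)c1c(OC(=O)/C(C)=C/C)cc(OCOC)c(CC=C(C)C)c1OCOC | intermediate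
18 | methyl (3S)-3-[2-hydroxy-4,6-bis(methoxymethoxy)-3-[(2E)-2-methylbut-2-enoyl]-5-(3-methylbut-2-en-1-yl)phenyl]hexanoate | CCC[C@@H](CC(=O)OC)c1c(O)c(C(=O)/C(C)=C/C)c(OCOC)c(CC=C(C)C)c1OCOC | intermediate (not isolated)
19 | methyl (3S)-3-[(2R,3S)-5,7-bis(methoxymethoxy)-2,3-dimethyl-6-(3-methylbut-2-en-1-yl)-4-oxo-3,4-dihydro-2H-chromen-8-yl]hexanoate | CCC[C@@H](CC(=O)OC)c1c(OCOC)c(CC=C(C)C)c(OCOC)c2c1O[C@H](C)[C@H](C)C2=O | intermediate
20 | methyl (3S)-3-[(2R,3S)-5,7-dihydroxy-2,3-dimethyl-6-(3-methylbut-2-en-1-yl)-4-oxo-3,4-dihydro-2H-chromen-8-yl]hexanoate (CNP0068017.4) | CCC[C@@H](CC(=O)OC)c1c(O)c(CC=C(C)C)c(O)c2c1O[C@H](C)[C@H](C)C2=O | target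

Total step count: 8
Longest linear sequence: 8 steps (resorcinol 1 to target 20)

Steps most likely to fail

Step 7 (key step). The radical pair may escape the solvent cage and return phenol 15 instead of recombining at C4a. The tigloyl alkene may also isomerise under the lamp before the quinine stage, or prolonged irradiation may degrade the ketone. The fallback makes the C4–C4a bond by carbonyl addition instead of acyl migration and sets out from 15. Magnesium-mediated ortho-formylation (MgCl2, Et3N, paraformaldehyde, MeCN, reflux) should give methyl (3S)-3-[3-formyl-2-hydroxy-4,6-bis(methoxymethoxy)-5-(3-methylbut-2-en-1-yl)phenyl]hexanoate F1. Nozaki–Hiyama–Kishi addition of (E)-2-bromobut-2-ene (CrCl2, catalytic NiCl2, DMF), which spares the ester, should give methyl (3S)-3-[2-hydroxy-3-[(2E)-1-hydroxy-2-methylbut-2-en-1-yl]-4,6-bis(methoxymethoxy)-5-(3-methylbut-2-en-1-yl)phenyl]hexanoate F2. Oxidation with MnO2 in CH2Cl2 comes back to the route at 18, which is then isolated and cyclised with (−)-quinine to 19 as in the second stage of step 7.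

Step 4. Reversible O-addition of the phenol may outrun C-alkylation at the hindered ortho carbon, a second alkylation may occur at the other ortho carbon, or facial selectivity may be poor with the aliphatic enal. The fallback sets out from 10 and 11 and uses acyl azolium instead of iminium catalysis: an N-heterocyclic-carbene-catalysed oxidative [3+3] annulation (chiral aminoindanol-derived N-mesityl triazolium chloride, DBU, 3,3',5,5'-tetra-tert-butyl-4,4'-diphenoquinone, toluene, rt). The phenol should attack C3 of the hexenoyl azolium through its ortho carbon and then lactonise, with the triazolium enantiomer chosen to give (4S). This comes back to the route at lactone 14, which is opened with NaOMe/MeOH as in step 5; no new compound is made.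

Step 3. The iridium boryl species may hydroborate or borylate the prenyl alkene, or the alkene may slow the catalyst so that arene borylation stalls. The fallback sets out from 3 and borylates before the alkene is present. The same iridium-catalysed borylation of 3 should give 2-[3,5-bis(methoxymethoxy)phenyl]-4,4,5,5-tetramethyl-1,3,2-dioxaborolane F3, and H2O2/NaOH oxidation should give 3,5-bis(methoxymethoxy)phenol F4. Silylation (i-Pr3SiCl, imidazole, DMF) should give [3,5-bis(methoxymethoxy)phenoxy]tri(propan-2-yl)silane F5. Lithiation with n-BuLi between the two OMOM groups should give {2,6-bis(methoxymethoxy)-4-[tri(propan-2-yl)silyloxy]phenyl}lithium F6, and prenyl bromide 4 should then give [3,5-bis(methoxymethoxy)-4-(3-methylbut-2-en-1-yl)phenoxy]tri(propan-2-yl)silane F7. Desilylation with n-Bu4NF in THF comes back to the route at 10.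

Further compounds
F1 | step 7 | methyl (3S)-3-[3-formyl-2-hydroxy-4,6-bis(methoxymethoxy)-5-(3-methylbut-2-en-1-yl)phenyl]hexanoate | CCC[C@@H](CC(=O)OC)c1c(O)c(C=O)c(OCOC)c(CC=C(C)C)c1OCOC
F2 | step 7 | methyl (3S)-3-[2-hydroxy-3-[(2E)-1-hydroxy-2-methylbut-2-en-1-yl]-4,6-bis(methoxymethoxy)-5-(3-methylbut-2-en-1-yl)phenyl]hexanoate (carbinol epimers) | CCC[C@@H](CC(=O)OC)c1c(O)c(C(O)/C(C)=C/C)c(OCOC)c(CC=C(C)C)c1OCOC
F0 | step 4 | none | none
F3 | step 3 | 2-[3,5-bis(methoxymethoxy)phenyl]-4,4,5,5-tetramethyl-1,3,2-dioxaborolane | COCOc1cc(OCOC)cc(c1)B1OC(C)(C)C(C)(C)O1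
F4 | step 3 | 3,5-bis(methoxymethoxy)phenol | COCOc1cc(O)cc(OCOC)c1
F5 | step 3 | [3,5-bis(methoxymethoxy)phenoxy]tri(propan-2-yl)silane | COCOc1cc(O[Si](C(C)C)(C(C)C)C(C)C)cc(OCOC)c1
F6 | step 3 | {2,6-bis(methoxymethoxy)-4-[tri(propan-2-yl)silyloxy]phenyl}lithium | [Li]c1c(OCOC)cc(O[Si](C(C)C)(C(C)C)C(C)C)cc1OCOC
F7 | step 3 | [3,5-bis(methoxymethoxy)-4-(3-methylbut-2-en-1-yl)phenoxy]tri(propan-2-yl)silane | COCOc1cc(O[Si](C(C)C)(C(C)C)C(C)C)cc(OCOC)c1CC=C(C)C
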